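A direct plan would form both depside esters by acylating phenol oxygens, with bromine atoms standing in for the flanking hydroxyls.
Tri-O-benzylgalloyl chloride A1 would acylate 3,5-dibromo-4-hydroxybenzaldehyde A2 to ester A3, and oxidation would give acid A4.
A4 would then be esterified with benzyl 3,5-dibromo-4-hydroxybenzoate A5 to give tetrabromide A6.
Fourfold borylation and oxidation would give tetraphenol A7, and hydrogenolysis would give the target.
Weakest would be the fourfold exchange of C–Br for C–OH: four hindered sites beside activated aryl esters would each have to react fully under base and then peroxide, and every shortfall would give a congener that is hard to remove.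
Next would be the two acylations of 2,6-dibromophenols, weak and hindered nucleophiles whose esters carry a good leaving group and would be open to cleavage and acyl transfer.
The oxidation of the formyl group of A3 would add length without complexity, since it only corrects an oxidation level chosen to avoid a protecting group.

The route would rest on the aryl C4–O bonds of rings A and B, not on the acyl–O bonds. C4 of a 3,5-dioxygenated benzoate lies between two oxygens and is sold as its bromide. Bromine–magnesium exchange would give an aryl nucleophile, and a diaroyl peroxide would serve as an electrophilic aroyloxy donor, a union made possible by polarity reversal at oxygen. The key step would deliver the oxygen to C4 of ring B already galloylated and complete the tridepside. No hindered phenol would be acylated, no hydroxyl would be made from a halide once the esters exist, no 4-phenol would be free to pass on its acyl group, and every carboxyl carbon would enter at the acid level.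

Key step: step 8

Remark: 4-bromo-3,5-dihydroxybenzoic acid and 3,4,5-tris(benzyloxy)benzoic acid are taken as commercial; the peroxy acids and diaroyl peroxides would be kept cold, shielded from light and used soon after they are made.

Step 1
Reactants: 1 4-bromo-3,5-dihydroxybenzoic acid
Product: 2 benzyl 3,5-bis(benzyloxy)-4-bromobenzoate
Conditions: BnBr (3.5 equiv), K2CO3 (4 equiv), DMF, 60 °C
Reagents that add atoms: benzyl bromide, BrCc1ccccc1
Why: Williamson etherification of both phenoxides and SN2 O-alkylation of the carboxylate should protect all three acidic groups in one operation with groups that the final hydrogenolysis removes.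

Step 2
Reactants: 2 benzyl 3,5-bis(benzyloxy)-4-bromobenzoate
Product: 3 3,5-bis(benzyloxy)-4-bromobenzoic acid
Conditions: LiOH·H2O (3 equiv), THF/H2O, 40 °C; then 1 M HCl
Reagents that add atoms: lithium hydroxide, [Li+].[OH-] (hydroxyl oxygen of the carboxyl group)
Why: Saponification of the benzyl ester (acyl–oxygen cleavage by hydroxide) should free the carboxyl group needed for the peroxide, while the aryl benzyl ethers and the aryl bromide are inert to aqueous base.

Step 3
Reactants: 3 3,5-bis(benzyloxy)-4-bromobenzoic acid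
Product: 4 3,5-bis(benzyloxy)-4-bromobenzoyl chloride
Conditions: (COCl)2 (1.3 equiv), cat. DMF, CH2Cl2, 0 °C to rt; evaporate
Reagents that add atoms: oxalyl chloride, O=C(Cl)C(=O)Cl (the chlorine atom)
Why: Chlorination of the acid through the Vilsmeier-type chloroiminium salt formed from DMF and oxalyl chloride should give the aroyl chloride under conditions that leave the aryl benzyl ethers and the aryl bromide untouched.

Step 4
Reactants: 3 3,5-bis(benzyloxy)-4-bromobenzoic acid; 4 3,5-bis(benzyloxy)-4-bromobenzoyl chloride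
Product: 6 bis[3,5-bis(benzyloxy)-4-bromobenzoyl] peroxide, via ring B peroxy acid 5 (not isolated)
Conditions: 4 in THF added to H2O2 (30% aq., 4 equiv), NaOH (2 equiv), cat. MgSO4·7H2O, THF/H2O, 0 °C; cold 1 M H2SO4, extract (CH2Cl2), dry (Na2SO4); then 3 (1.0 equiv), DCC (1.05 equiv), CH2Cl2, −10 to 0 °C, dark
Reagents that add atoms: hydrogen peroxide, OO (both peroxide oxygens)
Why: Perhydrolysis of the aroyl chloride by excess hydroperoxide anion, an alpha-effect nucleophile, should give peroxy acid 5, which the O-acylisourea formed from acid 3 and DCC then acylates on its terminal oxygen (carbodiimide-mediated diacyl peroxide synthesis), so that one acyl group comes from 4 and one from 3 under cold, neutral conditions that spare the aryl bromide and the benzyl ethers.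

Step 5
Reactants: 2 benzyl 3,5-bis(benzyloxy)-4-bromobenzoate; 6 bis[3,5-bis(benzyloxy)-4-bromobenzoyl] peroxide
Product: 8 benzyl 3,5-bis(benzyloxy)-4-{[3,5-bis(benzyloxy)-4-bromobenzoyl]oxy}benzoate, via arylmagnesium chloride 7 (not isolated)
Conditions: 2, iPrMgCl·LiCl (0.98 equiv), THF, −30 °C; then transfer into 6 (1.3 equiv), THF, −78 to −20 °C; aq. NH4Cl
Reagents that add atoms: isopropylmagnesium chloride–lithium chloride complex, CC(C)[Mg]Cl.[Li+].[Cl-] (magnesium and chlorine of intermediate 7 only; none of its atoms remain in 8)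
Why: Halogen–magnesium exchange at the C–Br bond flanked by two benzyloxy groups should be fast at a temperature where the benzyl ester survives, and the arylmagnesium should then attack a peroxide oxygen of 6 (O-acyloxylation of a Grignard reagent by a diaroyl peroxide, a substitution at oxygen) to give the aryl ester and the magnesium salt of 3, the slight deficit of exchange reagent and the inverse addition into excess peroxide keeping both the aryl bromide of 6 and the product ester from being attacked.

Step 6
Reactants: 9 3,4,5-tris(benzyloxy)benzoic acid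
Product: 10 3,4,5-tris(benzyloxy)benzoyl chloride
Conditions: (COCl)2 (1.3 equiv), cat. DMF, CH2Cl2, 0 °C to rt; evaporate
Reagents that add atoms: oxalyl chloride, O=C(Cl)C(=O)Cl (the chlorine atom)
Why: The same Vilsmeier-type chlorination should convert the galloyl acid of ring C into its chloride without touching the three benzyl ethers.

Step 7
Reactants: 9 3,4,5-tris(benzyloxy)benzoic acid; 10 3,4,5-tris(benzyloxy)benzoyl chloride
Product: 12 bis[3,4,5-tris(benzyloxy)benzoyl] peroxide, via ring C peroxy acid 11 (not isolated)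
Conditions: 10 in THF added to H2O2 (30% aq., 4 equiv), NaOH (2 equiv), cat. MgSO4·7H2O, THF/H2O, 0 °C; cold 1 M H2SO4, extract (CH2Cl2), dry (Na2SO4); then 9 (1.0 equiv), DCC (1.05 equiv), CH2Cl2, −10 to 0 °C, dark
Reagents that add atoms: hydrogen peroxide, OO (both peroxide oxygens)
Why: Perhydrolysis of the aroyl chloride followed by carbodiimide-mediated acylation of peroxy acid 11 by acid 9 should turn the galloyl unit of ring C into an electrophilic aroyloxy donor, the two meta benzyloxy groups offsetting the donor effect of the para one so that the peroxide should be stable enough to handle cold.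

Step 8
Reactants: 8 benzyl 3,5-bis(benzyloxy)-4-{[3,5-bis(benzyloxy)-4-bromobenzoyl]oxy}benzoate; 12 bis[3,4,5-tris(benzyloxy)benzoyl] peroxide
Product: 14 benzyl 3,5-bis(benzyloxy)-4-{[3,5-bis(benzyloxy)-4-{[3,4,5-tris(benzyloxy)benzoyl]oxy}benzoyl]oxy}benzoate, via depside arylmagnesium chloride 13 (not isolated)
Conditions: 8, iPrMgCl·LiCl (1.0 equiv), THF, −40 °C; then transfer into 12 (1.3 equiv), THF, −78 to −20 °C; aq. NH4Cl
Reagents that add atoms: isopropylmagnesium chloride–lithium chloride complex, CC(C)[Mg]Cl.[Li+].[Cl-] (magnesium and chlorine of intermediate 13 only; none of its atoms remain in 14)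
Why: Isopropylmagnesium chloride should exchange magnesium for the bromine at C4 of ring B, the only halogen-bearing carbon of 8 and one where two ortho benzyloxy groups and a para carbonyl group stabilise the aryl carbanion, and the arylmagnesium 13 should then attack one peroxide oxygen of 12 along the O–O axis with tri-O-benzylgallate as leaving group, so that the C4–O bond forms with its galloyl group already attached. The closest known reaction types are the halogen–magnesium exchange of functionalised aryl bromides and the O-acyloxylation of Grignard reagents by dibenzoyl peroxide. No ring is closed and no stereocentre is formed; the para position of the new depside bond is fixed by the bromine. The step needs chemoselectivity for the O–O bond over four kinds of carbonyl group (those of 12, the depside ester and the benzyl ester of 8 and 13, and the ester of the product). The weak O–O bond with its low-lying antibonding orbital, the poor carbonyl reactivity of a 2,6-disubstituted arylmagnesium at low temperature and the inverse addition into excess peroxide should provide it. Because the flanking oxygens are benzyl ethers and the C4 oxygen is never a free phenol, neither a hindered acylation nor an acyl migration enters.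

Step 9
Reactants: 14 benzyl 3,5-bis(benzyloxy)-4-{[3,5-bis(benzyloxy)-4-{[3,4,5-tris(benzyloxy)benzoyl]oxy}benzoyl]oxy}benzoate
Product: 15 3,5-dihydroxy-4-{[3,5-dihydroxy-4-{[3,4,5-trihydroxybenzoyl]oxy}benzoyl]oxy}benzoic acid
Conditions: H2 (1 atm), Pd/C (10% Pd), THF/EtOAc, rt
Reagents that add atoms: none
Why: Heterogeneous hydrogenolysis should cleave the seven benzyl ethers and the benzyl ester to toluene under neutral, aprotic conditions that leave both aryl ester bonds intact and give acyl migration little opportunity.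

Compound list
1 | 4-bromo-3,5-dihydroxybenzoic acid | O=C(O)c1cc(O)c(Br)c(O)c1 | starting material
2 | benzyl 3,5-bis(benzyloxy)-4-bromobenzoate | O=C(OCc1ccccc1)c1cc(OCc2ccccc2)c(Br)c(OCc2ccccc2)c1 | intermediate
3 | 3,5-bis(benzyloxy)-4-bromobenzoic acid | O=C(O)c1cc(OCc2ccccc2)c(Br)c(OCc2ccccc2)c1 | intermediate
4 | 3,5-bis(benzyloxy)-4-bromobenzoyl chloride | O=C(Cl)c1cc(OCc2ccccc2)c(Br)c(OCc2ccccc2)c1 | intermediate
5 | 3,5-bis(benzyloxy)-4-bromoperoxybenzoic acid | O=C(OO)c1cc(OCc2ccccc2)c(Br)c(OCc2ccccc2)c1 | intermediate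
6 | bis[3,5-bis(benzyloxy)-4-bromobenzoyl] peroxide | O=C(OOC(=O)c1cc(OCc2ccccc2)c(Br)c(OCc2ccccc2)c1)c1cc(OCc2ccccc2)c(Br)c(OCc2ccccc2)c1 | intermediate
7 | [2,6-bis(benzyloxy)-4-(benzyloxycarbonyl)phenyl]magnesium chloride | O=C(OCc1ccccc1)c1cc(OCc2ccccc2)c([Mg]Cl)c(OCc2ccccc2)c1 | intermediate
8 | benzyl 3,5-bis(benzyloxy)-4-{[3,5-bis(benzyloxy)-4-bromobenzoyl]oxy}benzoate | O=C(OCc1ccccc1)c1cc(OCc2ccccc2)c(OC(=O)c2cc(OCc3ccccc3)c(Br)c(OCc3ccccc3)c2)c(OCc2ccccc2)c1 | intermediate
9 | 3,4,5-tris(benzyloxy)benzoic acid | O=C(O)c1cc(OCc2ccccc2)c(OCc2ccccc2)c(OCc2ccccc2)c1 | starting material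
10 | 3,4,5-tris(benzyloxy)benzoyl chloride | O=C(Cl)c1cc(OCc2ccccc2)c(OCc2ccccc2)c(OCc2ccccc2)c1 | intermediate
11 | 3,4,5-tris(benzyloxy)peroxybenzoic acid | O=C(OO)c1cc(OCc2ccccc2)c(OCc2ccccc2)c(OCc2ccccc2)c1 | intermediate
12 | bis[3,4,5-tris(benzyloxy)benzoyl] peroxide | O=C(OOC(=O)c1cc(OCc2ccccc2)c(OCc2ccccc2)c(OCc2ccccc2)c1)c1cc(OCc2ccccc2)c(OCc2ccccc2)c(OCc2ccccc2)c1 | intermediate
13 | {2,6-bis(benzyloxy)-4-[(2,6-bis(benzyloxy)-4-(benzyloxycarbonyl)phenoxy)carbonyl]phenyl}magnesium chloride | O=C(OCc1ccccc1)c1cc(OCc2ccccc2)c(OC(=O)c2cc(OCc3ccccc3)c([Mg]Cl)c(OCc3ccccc3)c2)c(OCc2ccccc2)c1 | intermediate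
14 | benzyl 3,5-bis(benzyloxy)-4-{[3,5-bis(benzyloxy)-4-{[3,4,5-tris(benzyloxy)benzoyl]oxy}benzoyl]oxy}benzoate | O=C(OCc1ccccc1)c1cc(OCc2ccccc2)c(OC(=O)c2cc(OCc3ccccc3)c(OC(=O)c3cc(OCc4ccccc4)c(OCc4ccccc4)c(OCc4ccccc4)c3)c(OCc3ccccc3)c2)c(OCc2ccccc2)c1 | intermediate
15 | 3,5-dihydroxy-4-{[3,5-dihydroxy-4-{[3,4,5-trihydroxybenzoyl]oxy}benzoyl]oxy}benzoic acid | O=C(O)c1cc(O)c(OC(=O)c2cc(O)c(OC(=O)c3cc(O)c(O)c(O)c3)c(O)c2)c(O)c1 | target

Total step count: 9. Longest linear sequence: 7 steps (steps 1, 2, 3, 4, 5, 8 and 9); steps 6 and 7 form a two-step branch.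

Steps most likely to fail

Step 8. Isopropylmagnesium chloride or the arylmagnesium 13 could add to the depside carbonyl group of 8 faster than the bromine–magnesium exchange or the oxygen transfer proceeds, which would lead to acyl transfer and oligomers. The fallback sets out from 4 and 12 and comes back at 14; it reverses the order of the two C–O bond formations so that only monomers carry magnesium. Acid chloride 4 would be treated with KOtBu (THF, 0 °C) to give tert-butyl 3,5-bis(benzyloxy)-4-bromobenzoate F1. Exchange with iPrMgCl·LiCl (THF, −30 °C) would give [2,6-bis(benzyloxy)-4-(tert-butoxycarbonyl)phenyl]magnesium chloride F2, which would be added to peroxide 12 to give tert-butyl 3,5-bis(benzyloxy)-4-{[3,4,5-tris(benzyloxy)benzoyl]oxy}benzoate F3. TFA in CH2Cl2 at 0 °C would free 3,5-bis(benzyloxy)-4-{[3,4,5-tris(benzyloxy)benzoyl]oxy}benzoic acid F4, and H2O2 with DCC (CH2Cl2, −10 to 0 °C) would join two molecules of it to bis{3,5-bis(benzyloxy)-4-{[3,4,5-tris(benzyloxy)benzoyl]oxy}benzoyl} peroxide F5. Arylmagnesium 7, made from 2 as in step 5, would then attack F5 to give 14, the second aroyloxy half of F5 returning as F4.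

Step 5. Electron transfer from 7 to the peroxide followed by loss of CO2 from aroyloxy radicals, or attack at a peroxide carbonyl group, could outrun the substitution at oxygen. The fallback sets out from 2 and comes back at 8; it makes the same ester by the acyl–O bond. Arylmagnesium 7 would be trapped with B(OMe)3 to give dimethyl [2,6-bis(benzyloxy)-4-(benzyloxycarbonyl)phenyl]boronate F6, which would be oxidised in the same flask with H2O2 in AcOH/THF to benzyl 3,5-bis(benzyloxy)-4-hydroxybenzoate F7. Acid chloride 4 from step 3 would then acylate F7 (Et3N, DMAP, CH2Cl2, 0 °C to rt) to give 8.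

Step 9. Removal of eight benzyl groups over Pd could stall at poorly soluble, partly debenzylated intermediates, and a long reaction time would give room for acyl migration from O4 to O3. The fallback sets out from 14 and comes back at 15 without a new compound: a non-reductive Lewis-acid debenzylation with BCl3 and pentamethylbenzene as benzyl cation scavenger in CH2Cl2 at −78 °C, quenched cold with MeOH/CHCl3.

Further compounds
F1 | step 8 | tert-butyl 3,5-bis(benzyloxy)-4-bromobenzoate | CC(C)(C)OC(=O)c1cc(OCc2ccccc2)c(Br)c(OCc2ccccc2)c1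
F2 | step 8 | [2,6-bis(benzyloxy)-4-(tert-butoxycarbonyl)phenyl]magnesium chloride | CC(C)(C)OC(=O)c1cc(OCc2ccccc2)c([Mg]Cl)c(OCc2ccccc2)c1
F3 | step 8 | tert-butyl 3,5-bis(benzyloxy)-4-{[3,4,5-tris(benzyloxy)benzoyl]oxy}benzoate | CC(C)(C)OC(=O)c1cc(OCc2ccccc2)c(OC(=O)c2cc(OCc3ccccc3)c(OCc3ccccc3)c(OCc3ccccc3)c2)c(OCc2ccccc2)c1
F4 | step 8 | 3,5-bis(benzyloxy)-4-{[3,4,5-tris(benzyloxy)benzoyl]oxy}benzoic acid | O=C(O)c1cc(OCc2ccccc2)c(OC(=O)c2cc(OCc3ccccc3)c(OCc3ccccc3)c(OCc3ccccc3)c2)c(OCc2ccccc2)c1
F5 | step 8 | bis{3,5-bis(benzyloxy)-4-{[3,4,5-tris(benzyloxy)benzoyl]oxy}benzoyl} peroxide | O=C(OOC(=O)c1cc(OCc2ccccc2)c(OC(=O)c2cc(OCc3ccccc3)c(OCc3ccccc3)c(OCc3ccccc3)c2)c(OCc2ccccc2)c1)c1cc(OCc2ccccc2)c(OC(=O)c2cc(OCc3ccccc3)c(OCc3ccccc3)c(OCc3ccccc3)c2)c(OCc2ccccc2)c1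
F6 | step 5 | dimethyl [2,6-bis(benzyloxy)-4-(benzyloxycarbonyl)phenyl]boronate | COB(OC)c1c(OCc2ccccc2)cc(C(=O)OCc2ccccc2)cc1OCc1ccccc1
F7 | step 5 | benzyl 3,5-bis(benzyloxy)-4-hydroxybenzoate | O=C(OCc1ccccc1)c1cc(OCc2ccccc2)c(O)c(OCc2ccccc2)c1
F0 | step 9 | none | none
A1 | direct plan | 3,4,5-tris(benzyloxy)benzoyl chloride | O=C(Cl)c1cc(OCc2ccccc2)c(OCc2ccccc2)c(OCc2ccccc2)c1
A2 | direct plan | 3,5-dibromo-4-hydroxybenzaldehyde | O=Cc1cc(Br)c(O)c(Br)c1
A3 | direct plan | 2,6-dibromo-4-formylphenyl 3,4,5-tris(benzyloxy)benzoate | O=Cc1cc(Br)c(OC(=O)c2cc(OCc3ccccc3)c(OCc3ccccc3)c(OCc3ccccc3)c2)c(Br)c1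
A4 | direct plan | 3,5-dibromo-4-[3,4,5-tris(benzyloxy)benzoyloxy]benzoic acid | O=C(O)c1cc(Br)c(OC(=O)c2cc(OCc3ccccc3)c(OCc3ccccc3)c(OCc3ccccc3)c2)c(Br)c1
A5 | direct plan | benzyl 3,5-dibromo-4-hydroxybenzoate | O=C(OCc1ccccc1)c1cc(Br)c(O)c(Br)c1
A6 | direct plan | benzyl 3,5-dibromo-4-{3,5-dibromo-4-[3,4,5-tris(benzyloxy)benzoyloxy]benzoyl}oxybenzoate | O=C(OCc1ccccc1)c1cc(Br)c(OC(=O)c2cc(Br)c(OC(=O)c3cc(OCc4ccccc4)c(OCc4ccccc4)c(OCc4ccccc4)c3)c(Br)c2)c(Br)c1
A7 | direct plan | benzyl 3,5-dihydroxy-4-{3,5-dihydroxy-4-[3,4,5-tris(benzyloxy)benzoyloxy]benzoyl}oxybenzoate | O=C(OCc1ccccc1)c1cc(O)c(OC(=O)c2cc(O)c(OC(=O)c3cc(OCc4ccccc4)c(OCc4ccccc4)c(OCc4ccccc4)c3)c(O)c2)c(O)c1
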